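Compound numbers follow the order of the steps below and are used from the first section on. Ring B is numbered B1 to B6: B1 carries the ring A aryloxy group, B2 the methyl, B3 the methoxy, B4 a hydrogen, B5 the isopropyl and B6 the oxygen that links to ring C.

## Analysis of the target

The target 26 consists of three p-cymene-type rings joined by two diaryl ether bonds. Ring A is a 2-isopropyl-4-methoxy-5-methylphenyl group, ring B a pentasubstituted benzene, and ring C a 2-methyl-5-isopropyl-1,4-benzoquinone that carries the ether oxygen on the carbon next to its methyl group. There is no stereocentre and no stereogenic double bond, so stereochemistry appears only in intermediates and is erased again. The quinone is the most sensitive part: it is an oxidant, a Michael acceptor and labile to base and light. Rings A and B are both hydroquinone diethers (in ring A the methoxy is para to the aryloxy, in ring B the B3 methoxy is para to the B6 aryloxy), so the usual oxidative unmasking of a quinone from a dimethoxyarene would destroy them. The hard part is ring B: five substituents, three oxygens that must be told apart, and two aryl ether bonds on the neighbouring carbons B1 and B6, each flanked on both sides. No cheap arene has this pattern. The plan rests on the fact that the B1 and B3 oxygens sit 1,3 to each other across the B2 methyl, with the isopropyl on B5. That is the pattern of a 2-methyl-5-isopropylcyclohexane-1,3-dione with one extra oxygen on B6.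

## Retrosynthetic reasoning

**26 to 21 and 25.** The bond between the B6 oxygen and the quinone carbon is cut first. The quinone then enters last and already at its final oxidation level, so that no oxidation is needed in the presence of rings A and B. The forward reaction is an addition–elimination of the phenoxide of 21 on the bromine-bearing carbon of bromoquinone 25.

**25 to 23 to 22.** The bromine must sit next to the quinone methyl. Direct bromination of the unbrominated parent quinone would rely on a small steric bias between its two ring CH positions. Thymol 22 fixes the position by constitution: its free ortho and para positions are both brominated to give 23, and oxidation through the bromohydrin dienone 24 turns the para carbon into the second carbonyl with loss of that bromine.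

**21 to 20.** The B6 hydroxyl is carried as a benzyl ether from compound 1 onward. Hydrogenolysis removes it without touching methyl or aryl ethers, and it must go before the quinone is introduced because a quinone would not survive hydrogenation.

**20 to 16 and 19.** The B1–O–aryl bond is cut on the ring A side. Ring A is carvacrol 17 with one more oxygen, so it is bought, methylated to 18 and activated at the position para to the methoxy group as the symmetric diaryliodonium salt 19. Aryl transfer from hypervalent iodine is chosen because the phenol oxygen of 16 is flanked by a methyl and a benzyloxy group and the aryl group carries an ortho isopropyl.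

**16 to 12 to 11.** The arene is traced back to the cyclohexenone 12, one oxidation level lower. The forward reaction is an α-selenenylation and selenoxide elimination through 13, 14 and 15, and tautomerisation of 15 gives the phenol. Enone 12 is the methyl enol ether of dione 11 at B3. This is the point where the B1 and B3 oxygens become different: B3 lies next to the B4 methylene, B1 next to the benzyloxy-bearing B6.

**11 to 9.** The dione comes from the keto ester 9 by saponification and decarboxylation through acid 10. The ester is the activating group that the ring construction needs and has no further role.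

**9 to 6 and 7.** This is the key disconnection. The bonds B4–B5 and B2–B3 are cut, which opens ring B to enone 6 and dimethyl malonate 7. The cut is made here because it places all five substituents by connectivity and delivers the three oxygens as three different functions. The forward reaction must add the malonate to a hindered, α-oxygenated enone and then close the ring through the ethyl carbon, via adduct 8.

**6 to 4 and 5; 4 to 2 and 3; 2 to 1.** The C=C bond of 6 is cut to the α-benzyloxy β-ketophosphonate 4 and isobutyraldehyde 5. An olefination fixes which carbon carries the double bond, whereas a crossed aldol condensation of an unsymmetrical α-alkoxy ketone would have to enolise on one side only. Phosphonate 4 comes from acylation of the lithiated phosphonate 2 with ethyl propanoate 3, and 2 from benzyl chloromethyl ether 1 by an Arbuzov reaction.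

## Alternatives that were turned down

**Alternative 1: aryne route to ring B.**
- Disconnection: ring B stays aromatic, and the B5–isopropyl bond and the B6–heteroatom bond are cut together.
- Forward key step: 5-chloro-1,3-dimethoxy-2-methylbenzene A1 is lithiated next to chlorine and loses LiCl to give the B5–B6 aryne. An isopropyl Grignard reagent adds at B5, so the arylmagnesium sits at B6 next to a methoxy group, and a borate ester traps it as (6-isopropyl-2,4-dimethoxy-3-methylphenyl)boronic acid A2. Oxidation would give the B6 phenol.
- For it: no ring is built or aromatised, A1 is symmetric so the metalation has one outcome, and two adjacent bonds come from one flask. On step count to a fully substituted ring B it is stronger than the chosen route.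
- Against it: A2 carries the B1 and B3 oxygens as two methyl ethers of common origin, but the target needs an aryl ether on B1 and a methyl ether on B3. That calls for a B1-selective demethylation and then an ordered pair of hindered arylations on the neighbouring B1 and B6 hydroxyls, and the skeleton controls neither. The aryne addition rests on an inductive preference, and a secondary Grignard reagent can also reduce or deprotonate.
- Comparison: the chosen strategy is longer up to the ring B phenol but delivers the three oxygens as benzyl ether, ketone and enol ether, already distinguished.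

**Alternative 2: ring C by Moore ring expansion.**
- Disconnection: ring C is built on the B6 oxygen instead of being bought. The ring bond between the ketene-derived carbon and the former terminal methylene is cut, which leads back to the cyclobutenone 4-hydroxy-3-[6-isopropyl-2-(2-isopropyl-4-methoxy-5-methylphenoxy)-4-methoxy-3-methylphenoxy]-2-methyl-4-(3-methylbut-1-en-2-yl)cyclobut-2-en-1-one A3, assembled from a squarate ester, phenol 21 and an isopropyl-substituted vinyllithium.
- Forward key step: heating A3 opens the four-membered ring to a dienylketene, which closes by 6π electrocyclisation and tautomerises to the hydroquinone 3-[6-isopropyl-2-(2-isopropyl-4-methoxy-5-methylphenoxy)-4-methoxy-3-methylphenoxy]-5-isopropyl-2-methylbenzene-1,4-diol A4. Mild oxidation gives 26.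
- For it: the substitution pattern of ring C follows from connectivity, the quinone level appears only at the very end, and the electron-rich phenoxide of 21 never meets a quinone. On these points it is stronger than step 14.
- Against it: it needs the same phenol 21, so it does not solve ring B. It spends about five steps on a ring whose skeleton is that of thymol. The aryloxy group on the cyclobutenedione is itself a leaving group toward the organolithium, and the addition must choose between two carbonyls.
- Comparison: the chosen strategy puts its ring-forming effort where no commercial ring exists. The fallback for step 14 reaches the same hydroquinone by another way.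

**Alternative 3: ring A by Robinson annulation.**
- Disconnection: the hindered B1–O–aryl bond is replaced by an O-alkylation, and ring A is cut at a Michael bond (oxygen-bearing carbon to the neighbouring CH2) and an aldol bond (isopropyl-bearing carbon to the neighbouring CH).
- Forward key step: the enolate of 1-[2-(benzyloxy)-3-isopropyl-5-methoxy-6-methylphenoxy]-3-methylbutan-2-one A5, made from phenol 16, adds to 3-methylbut-3-en-2-one A6. The methyl ketone then condenses onto the isopropyl ketone to give 4-[2-(benzyloxy)-3-isopropyl-5-methoxy-6-methylphenoxy]-3-isopropyl-6-methylcyclohex-2-en-1-one A7. Dehydrogenation and O-methylation would complete ring A.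
- For it: the ether bond to the doubly flanked oxygen is made by SN2 chemistry, which is much less sensitive to the neighbouring groups than the aryl transfer of step 10. Here the alternative is stronger.
- Against it: it also starts from 16 and does not replace the ring B work. Four steps replace one arylation for a ring that is carvacrol plus one oxygen. The aldol closure must attack a hindered isopropyl ketone, A6 polymerises easily, A5 can enolise on either side, and A7 must be aromatised oxidatively next to the electron-rich ring B.
- Comparison: the chosen strategy uses annulation once, on ring B, and accepts one demanding arylation for ring A.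

Key step: step 4

Remark on the chemistry: compounds 8 to 15 are carried as racemic diastereomer and tautomer mixtures, because every sp3 centre of ring B is erased in step 7 and the target has no stereocentre.

## Route

Step 1
Reactants: 1 benzyl chloromethyl ether
Product: 2 diethyl [(benzyloxy)methyl]phosphonate
Conditions: P(OEt)3, neat, 110 °C, chloroethane distilled off
Reagents that add atoms: triethyl phosphite, CCOP(OCC)OCC
Why: Michaelis–Arbuzov reaction; the α-chloro ether alkylates phosphorus readily and chloride dealkylates the phosphonium intermediate.

Step 2
Reactants: 2 diethyl [(benzyloxy)methyl]phosphonate; 3 ethyl propanoate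
Product: 4 diethyl [1-(benzyloxy)-2-oxobutyl]phosphonate
Conditions: 2 (2.0 equiv), LiN(iPr)2 (LDA, 2.0 equiv), THF, −78 °C; then 3 (1.0 equiv), −78 → −20 °C; aq. NH4Cl
Reagents that add atoms: none
Why: Acylation of a lithiated phosphonate by an ester, the standard β-ketophosphonate synthesis; the second equivalent of lithiated 2 deprotonates the more acidic product, so no free amide base meets the enolisable ester, and the excess 2 should be recovered.

Step 3
Reactants: 4 diethyl [1-(benzyloxy)-2-oxobutyl]phosphonate; 5 2-methylpropanal (isobutyraldehyde)
Product: 6 (Z)-4-(benzyloxy)-6-methylhept-4-en-3-one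
Conditions: NaH, THF, 0 °C; then 5, 0 °C → rt
Reagents that add atoms: none
Why: Horner–Wadsworth–Emmons olefination of an α-alkoxy β-ketophosphonate; the isomer with acyl and isopropyl trans (Z by priority) should predominate, and the geometry is immaterial because both isomers converge in step 4.

Step 4
Reactants: 6 (Z)-4-(benzyloxy)-6-methylhept-4-en-3-one; 7 dimethyl malonate
Product: 9 methyl 5-(benzyloxy)-6-isopropyl-3-methyl-2,4-dioxocyclohexane-1-carboxylate, via Michael adduct 8 (not isolated)
Conditions: 7 (1.5 equiv), NaOMe (1.6 equiv), MeOH, rt; then 6, reflux; cold 1 M HCl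
Reagents that add atoms: none
Why: Methoxide generates the malonate anion, which adds reversibly to the β-carbon B5 of 6 and forms B4–B5; protonation of the resulting α-benzyloxy ketone enolate gives 8. Equilibrating enolisation of 8 on the ethyl side (B2) is followed by attack on one of the two equivalent malonate esters, which forms B2–B3 and expels methoxide. The closure is a 6-(enolendo)-exo-trig Claisen (Dieckmann-type) acylation, whereas the other enolate, at B6, could only close a four-membered ring. Product 9 is a cyclic β-diketone and β-keto ester and is deprotonated under the conditions, which drains the unfavourable Michael equilibrium of the β-branched, α-alkoxy acceptor. The closest known reaction is the tandem Michael–Claisen synthesis of 5-substituted cyclohexane-1,3-diones from enones and malonic esters, as in the preparation of dimedone. The centres B2, B4, B5 and B6 form without control, under thermodynamic equilibration where they are enolisable, and none survives step 7, so 9 is taken on as a mixture. The step needs 1,4- over 1,2-addition, which the soft and reversibly adding malonate secures; closure through B2, which ring size secures; and retention of the benzyloxy group, which holds because no carbanion of 8 or 9 is ever β to the carbon that carries it.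

Step 5
Reactants: 9 methyl 5-(benzyloxy)-6-isopropyl-3-methyl-2,4-dioxocyclohexane-1-carboxylate
Product: 11 4-(benzyloxy)-5-isopropyl-2-methylcyclohexane-1,3-dione, via keto acid 10 (not isolated)
Conditions: 2 M aq. NaOH, 80 °C; then HCl to pH 1–2, 70 °C
Reagents that add atoms: none
Why: Saponification and decarboxylation of a vinylogous β-keto acid, as in the classical dihydroresorcinol syntheses; the dione is protected as its enolate during the basic stage and the benzyl ether is stable to both stages.

Step 6
Reactants: 11 4-(benzyloxy)-5-isopropyl-2-methylcyclohexane-1,3-dione
Product: 12 6-(benzyloxy)-5-isopropyl-3-methoxy-2-methylcyclohex-2-en-1-one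
Conditions: MeOH, HC(OMe)3, TsOH·H2O (cat.), rt
Reagents that add atoms: methanol, CO
Why: Acid-catalysed vinylogous ester formation under equilibrating conditions; methanol should add to the B3 carbonyl, which is flanked by the B4 methylene, and the resulting O-methyl group, pushed away from the B2 methyl, points toward B4 instead of toward the benzyloxy-bearing B6, so kinetic and thermodynamic preference agree.

Step 7
Reactants: 12 6-(benzyloxy)-5-isopropyl-3-methoxy-2-methylcyclohex-2-en-1-one
Product: 16 2-(benzyloxy)-3-isopropyl-5-methoxy-6-methylphenol, via selenide 13 (not isolated), via selenoxide 14 (not isolated), via dienone 15 (not isolated)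
Conditions: LiN(iPr)2, THF, −78 °C; PhSeCl, −78 °C; then mCPBA (1.0 equiv), CH2Cl2, −78 °C; iPr2NH, −78 °C → rt
Reagents that add atoms: none
Why: Kinetic α′-deprotonation of the vinylogous ester at B6, selenenylation and selenoxide syn-elimination toward the B5 hydrogen give dienone 15, the keto tautomer of the phenol, which aromatises at once; selenenylation at the γ-carbon B4 would lead to the same phenol after elimination and tautomerisation.

Step 8
Reactants: 17 carvacrol (5-isopropyl-2-methylphenol)
Product: 18 4-isopropyl-2-methoxy-1-methylbenzene (carvacrol methyl ether)
Conditions: MeI, K2CO3, acetone, reflux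
Reagents that add atoms: iodomethane, CI
Why: Williamson O-methylation of a phenol.

Step 9
Reactants: 18 4-isopropyl-2-methoxy-1-methylbenzene
Product: 19 bis(2-isopropyl-4-methoxy-5-methylphenyl)iodonium 4-methylbenzenesulfonate
Conditions: I2, mCPBA, TsOH·H2O, CH2Cl2/CF3CH2OH, rt
Reagents that add atoms: iodine, II; 4-methylbenzenesulfonic acid, Cc1ccc(S(=O)(=O)O)cc1
Why: One-pot oxidative synthesis of a symmetric diaryliodonium tosylate from an electron-rich arene and iodine; both electrophilic substitutions should go para to the methoxy group, which gives the ring A substitution pattern.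

Step 10
Reactants: 16 2-(benzyloxy)-3-isopropyl-5-methoxy-6-methylphenol; 19 bis(2-isopropyl-4-methoxy-5-methylphenyl)iodonium 4-methylbenzenesulfonate
Product: 20 2-(benzyloxy)-1-isopropyl-3-(2-isopropyl-4-methoxy-5-methylphenoxy)-5-methoxy-4-methylbenzene
Conditions: tBuOK, THF, 0 °C; then 19, rt → 50 °C
Reagents that add atoms: none
Why: Metal-free O-arylation of a phenoxide with a diaryliodonium salt by ligand coupling at trivalent iodine, a reaction known to tolerate ortho substituents on both partners; the symmetric salt removes any question of which aryl group is transferred.

Step 11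
Reactants: 20 2-(benzyloxy)-1-isopropyl-3-(2-isopropyl-4-methoxy-5-methylphenoxy)-5-methoxy-4-methylbenzene
Product: 21 6-isopropyl-2-(2-isopropyl-4-methoxy-5-methylphenoxy)-4-methoxy-3-methylphenol
Conditions: H2 (1 atm), Pd/C, EtOAc/EtOH, rt
Reagents that add atoms: none
Why: Hydrogenolysis of a benzyl aryl ether; methyl and diaryl ethers are inert, and the air-sensitive phenol should be used directly under argon.

Step 12
Reactants: 22 thymol (2-isopropyl-5-methylphenol)
Product: 23 2,4-dibromo-6-isopropyl-3-methylphenol (4,6-dibromothymol)
Conditions: Br2 (2.05 equiv), AcOH, 15 °C → rt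
Reagents that add atoms: bromine, BrBr
Why: Electrophilic bromination at the only free ortho and para positions of the phenol.

Step 13
Reactants: 23 2,4-dibromo-6-isopropyl-3-methylphenol
Product: 25 3-bromo-5-isopropyl-2-methylcyclohexa-2,5-diene-1,4-dione, via bromohydrin dienone 24 (not isolated)
Conditions: PhI(OAc)2 (1.2 equiv), MeCN/H2O, 0 °C
Reagents that add atoms: water, O
Why: Hypervalent-iodine oxidation of a para-substituted phenol in aqueous medium; water adds at the para carbon and the geminal bromohydrin 24 collapses to the carbonyl, so the ortho bromine ends up next to the quinone methyl by constitution.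

Step 14
Reactants: 21 6-isopropyl-2-(2-isopropyl-4-methoxy-5-methylphenoxy)-4-methoxy-3-methylphenol; 25 3-bromo-5-isopropyl-2-methylcyclohexa-2,5-diene-1,4-dione
Product: 26 3-[6-isopropyl-2-(2-isopropyl-4-methoxy-5-methylphenoxy)-4-methoxy-3-methylphenoxy]-5-isopropyl-2-methylcyclohexa-2,5-diene-1,4-dione
Conditions: Cs2CO3, MeCN, 0 °C → rt, argon, dark
Reagents that add atoms: none
Why: Addition–elimination of a phenoxide on a 2-halo-1,4-benzoquinone; the bromine-bearing carbon is the most electrophilic site, the neighbouring carbon is blocked by methyl, and the only other open carbon is shielded by the isopropyl group.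

## Compound list

1 | benzyl chloromethyl ether | ClCOCc1ccccc1 | starting material
2 | diethyl [(benzyloxy)methyl]phosphonate | CCOP(=O)(COCc1ccccc1)OCC | intermediate
3 | ethyl propanoate | CCC(=O)OCC | starting material
4 | diethyl [1-(benzyloxy)-2-oxobutyl]phosphonate (racemic) | CCC(=O)C(OCc1ccccc1)P(=O)(OCC)OCC | intermediate
5 | 2-methylpropanal (isobutyraldehyde) | CC(C)C=O | starting material
6 | (Z)-4-(benzyloxy)-6-methylhept-4-en-3-one | CCC(=O)/C(OCc1ccccc1)=C/C(C)C | intermediate
7 | dimethyl malonate | COC(=O)CC(=O)OC | starting material
8 | dimethyl 2-[4-(benzyloxy)-2-methyl-5-oxoheptan-3-yl]malonate (diastereomer mixture, not isolated) | CCC(=O)C(OCc1ccccc1)C(C(C)C)C(C(=O)OC)C(=O)OC | intermediate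
9 | methyl 5-(benzyloxy)-6-isopropyl-3-methyl-2,4-dioxocyclohexane-1-carboxylate (diastereomer mixture) | COC(=O)C1C(C(C)C)C(OCc2ccccc2)C(=O)C(C)C1=O | intermediate
10 | 5-(benzyloxy)-6-isopropyl-3-methyl-2,4-dioxocyclohexane-1-carboxylic acid (not isolated) | OC(=O)C1C(C(C)C)C(OCc2ccccc2)C(=O)C(C)C1=O | intermediate
11 | 4-(benzyloxy)-5-isopropyl-2-methylcyclohexane-1,3-dione (diastereomer mixture) | CC1C(=O)CC(C(C)C)C(OCc2ccccc2)C1=O | intermediate
12 | 6-(benzyloxy)-5-isopropyl-3-methoxy-2-methylcyclohex-2-en-1-one (diastereomer mixture) | COC1=C(C)C(=O)C(OCc2ccccc2)C(C(C)C)C1 | intermediate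
13 | 6-(benzyloxy)-5-isopropyl-3-methoxy-2-methyl-6-(phenylselanyl)cyclohex-2-en-1-one (not isolated) | COC1=C(C)C(=O)C(OCc2ccccc2)([Se]c2ccccc2)C(C(C)C)C1 | intermediate
14 | 6-(benzyloxy)-5-isopropyl-3-methoxy-2-methyl-6-(phenylseleninyl)cyclohex-2-en-1-one (not isolated) | COC1=C(C)C(=O)C(OCc2ccccc2)([Se](=O)c2ccccc2)C(C(C)C)C1 | intermediate
15 | 2-(benzyloxy)-3-isopropyl-5-methoxy-6-methylcyclohexa-2,5-dien-1-one (not isolated) | COC1=C(C)C(=O)C(OCc2ccccc2)=C(C(C)C)C1 | intermediate
16 | 2-(benzyloxy)-3-isopropyl-5-methoxy-6-methylphenol | COc1cc(C(C)C)c(OCc2ccccc2)c(O)c1C | intermediate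
17 | carvacrol (5-isopropyl-2-methylphenol) | Cc1ccc(C(C)C)cc1O | starting material
18 | 4-isopropyl-2-methoxy-1-methylbenzene | COc1cc(C(C)C)ccc1C | intermediate
19 | bis(2-isopropyl-4-methoxy-5-methylphenyl)iodonium 4-methylbenzenesulfonate | COc1cc(C(C)C)c([I+]c2cc(C)c(OC)cc2C(C)C)cc1C.Cc1ccc(S(=O)(=O)[O-])cc1 | intermediate
20 | 2-(benzyloxy)-1-isopropyl-3-(2-isopropyl-4-methoxy-5-methylphenoxy)-5-methoxy-4-methylbenzene | COc1cc(C(C)C)c(Oc2c(C)c(OC)cc(C(C)C)c2OCc2ccccc2)cc1C | intermediate
21 | 6-isopropyl-2-(2-isopropyl-4-methoxy-5-methylphenoxy)-4-methoxy-3-methylphenol | COc1cc(C(C)C)c(Oc2c(C)c(OC)cc(C(C)C)c2O)cc1C | intermediate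
22 | thymol (2-isopropyl-5-methylphenol) | Cc1ccc(C(C)C)c(O)c1 | starting material
23 | 2,4-dibromo-6-isopropyl-3-methylphenol | Cc1c(Br)cc(C(C)C)c(O)c1Br | intermediate
24 | 2,4-dibromo-4-hydroxy-6-isopropyl-3-methylcyclohexa-2,5-dien-1-one (not isolated) | CC1=C(Br)C(=O)C(C(C)C)=CC1(O)Br | intermediate
25 | 3-bromo-5-isopropyl-2-methylcyclohexa-2,5-diene-1,4-dione | CC1=C(Br)C(=O)C(C(C)C)=CC1=O | intermediate
26 | 3-[6-isopropyl-2-(2-isopropyl-4-methoxy-5-methylphenoxy)-4-methoxy-3-methylphenoxy]-5-isopropyl-2-methylcyclohexa-2,5-diene-1,4-dione | COc1cc(C(C)C)c(Oc2c(C)c(OC)cc(C(C)C)c2OC2=C(C)C(=O)C=C(C(C)C)C2=O)cc1C | target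

## Step count and risks

Total step count: 14. Longest linear sequence: 10 steps (steps 1 to 7, then 10, 11 and 14). Steps 8 and 9 (ring A) and steps 12 and 13 (ring C) are side branches.

**Step 4 (key step).** The conjugate addition may stall. The β-carbon of 6 is branched and is also the β-carbon of an enol ether, so retro-Michael reaction, base-induced deconjugation and self-condensation of 6 can outrun ring closure. Fallback: it sets out from 6 and returns at 11, making the same two bonds in separate operations. 1-Methoxy-1-(trimethylsilyloxy)ethene F1 is added to 6 under TiCl4 in CH2Cl2 at −78 °C (Mukaiyama–Michael addition, with the Lewis acid chelated between the carbonyl and the benzyloxy oxygen). This should give methyl 4-(benzyloxy)-3-isopropyl-5-oxoheptanoate F2 after work-up. Treatment of F2 with tBuOK in THF closes the ring through the ethyl carbon to 11 directly, and step 5 is not needed.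

**Step 6.** Methylation may occur at the B1 oxygen, or give a mixture that does not equilibrate cleanly; this would exchange the positions of the methoxy group and ring A. Fallback: it sets out from 11 and returns at 16, moving the differentiation to the aromatic stage. The dianion of 11 (LiN(iPr)2, 2.2 equiv) is selenenylated to 4-(benzyloxy)-5-isopropyl-2-methyl-6-(phenylselanyl)cyclohexane-1,3-dione F3. Oxidation and elimination as in step 7 give 4-(benzyloxy)-5-isopropyl-2-methylbenzene-1,3-diol F4. Of its two hydroxyls, only the B3 hydroxyl has a free ortho position and no neighbouring benzyloxy group, so one equivalent of MeI with K2CO3 should methylate it preferentially and give 16.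

**Step 7.** Deprotonation at the fully substituted B6 may be slow. In addition, the electron-rich phenol, once formed, may be oxidised further by peracid or by the selenium by-products. Fallback: it sets out from 12 and returns at 16 and makes no new compound (F0). It is a palladium-catalysed aerobic dehydrogenation of the cyclohexenone (Pd(OCOCF3)2, 2-(dimethylamino)pyridine, TsOH, O2, DMSO, 80 °C), which needs neither a strong base nor a peroxide.

**Step 10.** Aryl transfer from the electron-rich, ortho-isopropyl iodonium salt to a phenoxide flanked by methyl and benzyloxy may be slow. The salt could then decompose by base-induced elimination to an aryne, or the phenoxide could be oxidised by electron transfer. Fallback: it sets out from 18 and 16 and returns at 20. Iodination of 18 para to the methoxy group (N-iodosuccinimide, cat. CF3CO2H, MeCN) gives 1-iodo-2-isopropyl-4-methoxy-5-methylbenzene F5. F5 is coupled with 16 by copper catalysis (CuI, picolinic acid, K3PO4, DMSO, 100 °C), an Ullmann-type ether synthesis.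

**Step 13.** The bromide that is released may be re-oxidised to electrophilic bromine by the iodine reagent, which consumes oxidant and can lead to bromination of the quinone. Fallback: it sets out from 22 and returns at 25 and avoids any loss of bromide. Ortho-selective monobromination of 22 (N-bromosuccinimide, cat. iPr2NH, CH2Cl2) gives 2-bromo-6-isopropyl-3-methylphenol F6. Its free para position is then oxidised with (KSO3)2NO (Fremy's salt) in buffered aqueous acetone to give 25.

**Step 14.** The phenoxide of 21 is a p-methoxyphenoxide and may transfer an electron to the quinone, which would oxidise ring B and reduce 25 instead of giving substitution. Conjugate addition at the unsubstituted quinone carbon is a second possible diversion. Fallback: it sets out from 25 and 21 and returns at 26, attaching ring C at the hydroquinone level.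
- Reduction of 25 with Na2S2O4 gives 3-bromo-5-isopropyl-2-methylbenzene-1,4-diol F7.
- Benzylation (BnBr, K2CO3, DMF) gives 1,4-bis(benzyloxy)-3-bromo-5-isopropyl-2-methylbenzene F8.
- Palladium-catalysed C–O coupling of F8 with 21 (Pd(OAc)2, tBuXPhos, K3PO4, toluene, 100 °C) gives 1,4-bis(benzyloxy)-3-[6-isopropyl-2-(2-isopropyl-4-methoxy-5-methylphenoxy)-4-methoxy-3-methylphenoxy]-5-isopropyl-2-methylbenzene F9.
- Hydrogenolysis (H2, Pd/C) gives 3-[6-isopropyl-2-(2-isopropyl-4-methoxy-5-methylphenoxy)-4-methoxy-3-methylphenoxy]-5-isopropyl-2-methylbenzene-1,4-diol F10.
- Ag2O in ether oxidises only the free hydroquinone and gives 26.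

This fallback exchanges the redox problem for a steric one, since the coupling forms an ether with four ortho substituents.

## Further compounds

F1 | step 4 | 1-methoxy-1-(trimethylsilyloxy)ethene | COC(=C)O[Si](C)(C)C
F2 | step 4 | methyl 4-(benzyloxy)-3-isopropyl-5-oxoheptanoate (diastereomer mixture) | CCC(=O)C(OCc1ccccc1)C(C(C)C)CC(=O)OC
F3 | step 6 | 4-(benzyloxy)-5-isopropyl-2-methyl-6-(phenylselanyl)cyclohexane-1,3-dione (diastereomer mixture) | CC1C(=O)C([Se]c2ccccc2)C(C(C)C)C(OCc2ccccc2)C1=O
F4 | step 6 | 4-(benzyloxy)-5-isopropyl-2-methylbenzene-1,3-diol | Cc1c(O)cc(C(C)C)c(OCc2ccccc2)c1O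
F0 | step 7 | none | none
F5 | step 10 | 1-iodo-2-isopropyl-4-methoxy-5-methylbenzene | COc1cc(C(C)C)c(I)cc1C
F6 | step 13 | 2-bromo-6-isopropyl-3-methylphenol | Cc1ccc(C(C)C)c(O)c1Br
F7 | step 14 | 3-bromo-5-isopropyl-2-methylbenzene-1,4-diol | Cc1c(Br)c(O)c(C(C)C)cc1O
F8 | step 14 | 1,4-bis(benzyloxy)-3-bromo-5-isopropyl-2-methylbenzene | Cc1c(Br)c(OCc2ccccc2)c(C(C)C)cc1OCc1ccccc1
F9 | step 14 | 1,4-bis(benzyloxy)-3-[6-isopropyl-2-(2-isopropyl-4-methoxy-5-methylphenoxy)-4-methoxy-3-methylphenoxy]-5-isopropyl-2-methylbenzene | COc1cc(C(C)C)c(Oc2c(C)c(OC)cc(C(C)C)c2Oc2c(C)c(OCc3ccccc3)cc(C(C)C)c2OCc2ccccc2)cc1C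
F10 | step 14 | 3-[6-isopropyl-2-(2-isopropyl-4-methoxy-5-methylphenoxy)-4-methoxy-3-methylphenoxy]-5-isopropyl-2-methylbenzene-1,4-diol | COc1cc(C(C)C)c(Oc2c(C)c(OC)cc(C(C)C)c2Oc2c(C)c(O)cc(C(C)C)c2O)cc1C
A1 | alternative 1 | 5-chloro-1,3-dimethoxy-2-methylbenzene | COc1cc(Cl)cc(OC)c1C
A2 | alternative 1 | (6-isopropyl-2,4-dimethoxy-3-methylphenyl)boronic acid | COc1cc(C(C)C)c(B(O)O)c(OC)c1C
A3 | alternative 2 | 4-hydroxy-3-[6-isopropyl-2-(2-isopropyl-4-methoxy-5-methylphenoxy)-4-methoxy-3-methylphenoxy]-2-methyl-4-(3-methylbut-1-en-2-yl)cyclobut-2-en-1-one | COc1cc(C(C)C)c(Oc2c(C)c(OC)cc(C(C)C)c2OC2=C(C)C(=O)C2(O)C(=C)C(C)C)cc1C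
A4 | alternative 2 | 3-[6-isopropyl-2-(2-isopropyl-4-methoxy-5-methylphenoxy)-4-methoxy-3-methylphenoxy]-5-isopropyl-2-methylbenzene-1,4-diol | COc1cc(C(C)C)c(Oc2c(C)c(OC)cc(C(C)C)c2Oc2c(C)c(O)cc(C(C)C)c2O)cc1C
A5 | alternative 3 | 1-[2-(benzyloxy)-3-isopropyl-5-methoxy-6-methylphenoxy]-3-methylbutan-2-one | COc1cc(C(C)C)c(OCc2ccccc2)c(OCC(=O)C(C)C)c1C
A6 | alternative 3 | 3-methylbut-3-en-2-one | CC(=C)C(C)=O
A7 | alternative 3 | 4-[2-(benzyloxy)-3-isopropyl-5-methoxy-6-methylphenoxy]-3-isopropyl-6-methylcyclohex-2-en-1-one (diastereomer mixture) | CC1CC(Oc2c(C)c(OC)cc(C(C)C)c2OCc2ccccc2)C(C(C)C)=CC1=O
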